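Start at the reservoir. You wanted a quick number and you suspect the protic impurity, but 0.100 mM of it against 2.0 mM of starting material costs 5.00% of the substrate, so set it aside and write the balance of the reagent.

starting material 2.0 mM; reagent in the second phase 1.00 equiv; protic impurity 0.100 mM; time 12 s; volume of the second phase over the first 0.50

    starting material + reagent in the reaction phase → target (k1 = 150 M⁻¹ s⁻¹)
    reagent in the reaction phase → decomposed reagent (k2 = 0.0867 s⁻¹)
    target → over-reaction product (k3 = 0.177 s⁻¹)
    starting material + protic impurity → quenched substrate (k4 = 7560 M⁻¹ s⁻¹)
    reagent in the reaction phase ⇌ reagent in the second phase, rate k5*([reagent in the reaction phase] - [reagent in the second phase]/K5) per volume of the first phase (K5 = 2.6, k5 = 0.0554 s⁻¹)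

- in the second phase: reagent in the second phase; everything else is in the first
- charges count per volume of the first phase; a concentration in a rate is the amount of a species over the volume of its own phase; every rate counts per litre of the first phase
- run time (flask): 12 s

- the target standing at 12 s, as a percentage of the starting material charged
- the change that raises the amount of target at 12 s, in percent of the starting material charged most ("none" if none brings more than 2 percentage points) (beta / zeta / none)
- amount of target at 12 s, in percent of the starting material charged, after zeta

Take the reagent in the second phase. While the reaction phase holds little of it, the reservoir empties like a tank through a valve, with a drain time 23.5 s: the volume ratio times the partition ratio, over the transfer coefficient. One equivalent over that time is a first feed of 0.0852 mM s⁻¹, and the feed decays with the same time constant.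

Hold starting material at what the impurity leaves, 1.90 mM. Arriving reagent then meets a pseudo-first-order capture of 0.285 s⁻¹, against decomposition at 0.0867 s⁻¹ and return at 0.0554 s⁻¹, so capture takes a share of 66.7%. The reagent settles in 2.34 s and the target lives 5.65 s, both shorter than the run, so as an estimate let the target follow its making. Multiply the feed at the end by the share, divide by the over-reaction constant, and I commit to 9.63%. Beta doubles the feed throughout, giving about 19.3%. Zeta halves the drain time and gives 10.2%. Choose beta.

The forecast gives 9.2%, beta and 12.7% after zeta, holding that “slow transfer from the second phase limits the reagent supply”. The flask gives 9.25%, then beta with a gain of 7.5 percentage points against 3.7 points for zeta, and 12.9% after zeta, so my zeta number reads 2.7 points low, and my gain for beta, 9.6 points, reads higher than the flask's. Moving the target at 12 s by 5 points takes 0.437 equiv or 1.64 equiv of reagent in the second phase.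

In this flask the target's half-life by over-reaction, 3.9 s, is shorter than the reservoir's half-time from the drain time, 16.3 s, and the drain time reckons 60.0% of the reagent's charge still in the second phase at 12.0 s, where the flask holds 63.7%. The same charge read at 50 s holds 17.5% there against 11.9% from the drain time, and its target stands at 2.75%.

Its constants stand for no real mixture.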